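The numbers in the tables were generated by integration for an exercise; noise was put on by code.

J units are conserved in this closed flask: on the steps thought possible, J plus G plus Q, with one Q counted as two, stays at 100 percent of the J charged. Neither G nor Q stands on the left of a listed step, so a later gain in G has to come out of free J. I therefore carry one quantity: the headroom H, the free J at the moment of acting, in percent of the J charged, read here as the mean of the violet J readings, 0.675%.

| flask | J | E | temperature | remark | time |
|---|---|---|---|---|---|
| violet | 10 mM | 1 µM | 40 °C | the very flask that is asked about, followed so far |  |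
| green | 15 mM | 1 µM | 35 °C | run made earlier |  |
| flask | 10 mM | 1.0 µM | 40 °C |  | 8.0 d |

| run | time / h | G / % | J / % |
|---|---|---|---|
| violet | 12.0 | 50.7 | 0.1 |
| violet | 30.0 | 53.0 | 0 |
| violet | 72.0 | 50.4 | 1.5 |
| violet | 144 | 52.2 | 1.1 |
| green | 0.667 | 15.2 | 27.5 |
| green | 1.33 | 38.7 | 0 |
| green | 3.00 | 39.1 | 0 |
| green | 8.00 | 40.2 | 0 |

(readings scatter by 1 percentage point)

* G, in percent of the J first charged, at 8.0 d
* what to do for the largest gain in G; "none" if nothing gains more than 2 percentage points (oak / cedar / birch / ash / none)
* G present, with what was taken out counted in, in percent of the J first charged, after cedar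
* G present, with what was taken out counted in, in percent of the J first charged, after birch

- oak: at 8.0 d raise the temperature by 10 K, then wait 8.0 d
- cedar: at 8.0 d take out 90% of the G then present, then wait 8.0 d
- birch: at 8.0 d add E, 50.0% of the amount charged, then wait 8.0 d
- ash: change nothing and wait 8.0 d more

- percent here means J units held: one Q counts as two
- G taken out counts as made
- the earlier runs were read with a standard deviation of 1 percentage point
- steps thought possible: 2 J -> Q; E -> D; J + E -> G + E
- additions bring no volume worth counting

The crossing comes early. The violet flask reads J at 0.1% after 12.0 h, well before the 8.0 d at which I act, and the green run reads 0% after 1.33 h. Up to that crossing J feeds both G and Q; past it J, the limiting reagent, has H to give. The violet G readings average 51.6%, and that is my figure for G now.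

Now the settings by hand. Oak raises the temperature by 10 K, but the steps that use J still share the same H of 0.675%. Cedar takes out 90% of the G, which is a reactant in no listed step, and G taken out counts as made, so my total stays at 51.6% plus whatever of H turns into G. Birch adds E at 50.0% of the charge, with H of J to work on. Ash waits 8.0 d on the same H. H stands below the 2 percentage points margin, though each reading scatters by 1 point, so I choose none.

The forecast gives 51.6% (50.7% to 52.5%) now, 51.6% after cedar, 51.8% after birch and none as the best choice, saying “The split between G and Q was therefore fixed early”.

The flask gives 51.4% of G at 8.0 d, 51.4% after cedar, 51.4% after birch, and none as the best choice.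

    2 J → Q (k = 2.30 /M/min, Ea = 66.0 kJ/mol)
    E → D (k = 5.80 × 10⁻⁵ /min, Ea = 266 kJ/mol)
    J + E → G + E, rate k3*[J]*[E]/(1 + ([J]/Km3) + ([J]/Ksi3)^2) (0.350 mM, 0.930 mM, k = 14000 /M/s, Ea = 30.0 kJ/mol)
    (constants at 40 °C)

With H read at 0.675%, under the 2 points margin, oak, cedar, birch and ash gain 0 points, 0 points, 0 points and 0 points; at 192 h the flask holds J at 0% beside E at 51.3% of its charge. The neighbour flask at 15 °C ends with G at 70.3% and Q at 29.7%, yet its headroom at 192 h is 0%, below the 2 points margin, with E at >99.9% of its charge.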